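Read both runs by the fraction of the electrophile left, not by the product made, and ask first where that fraction stops.

| flask | electrophile | nucleophile | protic impurity | remark | time |
|---|---|---|---|---|---|
| Wednesday's | 0.10 M | 0.14 M | 0.050 M | run made earlier |  |
| Thursday's | 0.10 M | 0.22 M | 0.050 M | run made earlier |  |
| flask | 0.10 M |  | 0.0500 M |  | 6.0 min |

- Wednesday's (time / min: product / %, electrophile / %): 1.33: 65.1, 35.2; 3.00: 68.6, 31.9; 4.00: 69.3, 31.9; 6.00: 68.2, 31.0; 8.00: 68.3, 30.9
- Thursday's (time / min: product / %, electrophile / %): 0.667: 77.0, 23.1; 2.00: 93.0, 7.1; 3.00: 95.4, 4.1; 5.00: 98.0, 2.0; 8.00: 98.4, 1.0

(standard deviation of a reading: 0.3 percentage points)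

1. the concentration of nucleophile at which the part of the electrophile that has reacted at 6.0 min is just 50%, in M

- the amount of nucleophile is what is sought; it is there from the start
- steps under discussion: electrophile + nucleophile <-> acid set free + product; nucleophile + acid set free <-> protonated nucleophile; nucleophile + protic impurity -> quenched reagent

Wednesday's flask, charged with 1.40 nucleophile per electrophile, goes from 31.9% left at 3.00 min to 30.9% at 8.00 min, a drift of 1 percentage point. Thursday's flask, with more nucleophile, ends at 1.0% left, which marks the nucleophile as the limiting reagent on Wednesday.

What does one electrophile cost? Wednesday's readings give 2.03 for the spend, the nucleophile charged per electrophile reacted at the last reading, 8.00 min. For 50% reacted, this reckoning therefore charges the spend times that part, 1.01 of the electrophile charge, or 0.101 M.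

Is 6.0 min long enough? It is twice the time at which Wednesday's flask had reached its drift, but this flask holds less nucleophile, and that remains the doubt.

The forecast gives 0.1016 M, on the ground that “Two nucleophile per electrophile, with a slow quench, fits instead”.

The flask gives 0.101 M.

    electrophile + nucleophile ⇌ acid set free + product (K = 0.340, k = 0.330 L mol⁻¹ s⁻¹)
    nucleophile + acid set free ⇌ protonated nucleophile, settled at all times (K = 70000 L mol⁻¹)
    nucleophile + protic impurity → quenched reagent (k = 0.00260 L mol⁻¹ s⁻¹)

Divided by the spend, the charge found for this flask comes to 50.0% of the electrophile, while Thursday's charge so divided comes to 109%, more than the electrophile charged, and Thursday's flask reads 1.0% left at 8.00 min. At 6.00 min the step of electrophile with nucleophile in this flask relaxes, both ways together, with a half-life of 0.175 min, short against 6.0 min. The half-life of the nucleophile by the quench alone, the other concentrations as charged, is longer than 6.0 min, at 89 min.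

The runs come from a simulation for substances that don't exist.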